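| flask | substrate | remark | time |
|---|---|---|---|
| maple | 0.10 M | the very flask that is asked about, followed so far |  |
| birch | 0.20 M | run made earlier |  |
| flask | 0.10 M |  | 50 min |

| run | time / min | isomer of the product / % | target / % |
|---|---|---|---|
| maple | 1.50 | 0.8 | 1.8 |
| maple | 3.00 | 1.7 | 3.0 |
| maple | 5.00 | 1.8 | 5.1 |
| maple | 6.00 | 1.5 | 5.3 |
| birch | 4.00 | 1.7 | 3.1 |
| birch | 12.0 | 2.0 | 8.9 |
| birch | 25.0 | 4.2 | 15.3 |
| birch | 40.0 | 4.9 | 20.1 |

(each reading ± 0.5 percentage points)

- in percentages every species weighs as the substrate in it: one idle adduct counts as two
- for target the idle adduct is counted in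
- the numbers in the tables scatter with a standard deviation of 0.5 percentage points
- steps that have been proposed: intermediate <-> target; intermediate <-> isomer of the product; substrate -> intermediate; substrate + target <-> idle adduct; intermediate -> side product; substrate <-> dormant form
- in an amount of target, one idle adduct counts as one target

- ratio of isomer of the product to target at 1.5 min
- ratio of isomer of the product to target at 50 min

**What does a target reading count?** Free target plus target held in idle adduct, so adduct formation moves no target out of the reading.

**What is the ratio at 1.5 min in maple?** The reading there gives 0.444, but with so little target its scatter is 0.290, so it says little.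

**What do you use instead?** The 8 isomer readings sum to 18.6% and the target readings to 62.6%. Their quotient is the branching ratio, isomer made per target made from the intermediate (a selectivity factor): 0.297, with scatter 0.0236.

**Maple alone gives 0.382. Why pool?** That value has a scatter of 0.0704, and it stands 0.0850 above the pool. Both proposed steps leave the same intermediate, so I assume the charge does not change their ratio.

**And at 50 min?** The last birch reading, at 40.0 min, gives 0.244 and shows no rise, so I commit to 0.297 at both times in maple.

The forecast differs, with 0.48 (0.32 to 0.68) and 0.26 (0.2 to 0.34), the isomer being one that “relaxes through the intermediate towards a plateau”.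

Maple gives 0.295 at 1.5 min and 0.312 at 50 min.

    intermediate ⇌ target (K = 13.0, k = 0.0126 s⁻¹)
    intermediate ⇌ isomer of the product (K = 40.6, k = 0.00373 s⁻¹)
    substrate → intermediate (k = 5.40 × 10⁻⁴ s⁻¹)
    substrate + target ⇌ idle adduct, settled at all times (K = 430 L mol⁻¹)
    intermediate → side product (k = 9.90 × 10⁻⁵ s⁻¹)
    substrate ⇌ dormant form (K = 2.60, k = 0.00790 s⁻¹)

In maple the isomer of the product has a half-life of 130 min for going back, longer than the 50 min run. Maple's ratio at 50 min stands 0.0150 above the branching ratio 0.297, and by 500 min maple holds 49.8% isomer against 30.0% target. The neighbour flask at 0.040 M also starts at 0.296 and reaches 0.374 at 50 min.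

The data are calculated on assumed constants, noise included.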